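**Retrosynthetic overview**
- The target comes from a hydroxy dienoate by O-sulfation and saponification; the dienoate comes from a decalin keto aldehyde by Wittig extension at C1 and reduction of the C7 ketone.
- Ring A is closed last, onto ring B: an amine-catalysed alkenylation/Michael cascade of a dienal tethered to a 2-methylcyclohex-2-enone forms the C2–butenyl and C1–C8a bonds.
- Key step: ring B is made by a one-carbon ring expansion (FeCl3 opening of a siloxycyclopropane, Ito–Saegusa type) of a cyclopentanone silyl enol ether. This turns the easily made 3-alkenylcyclopentanone enolate into the 4-alkenyl-2-methylcyclohex-2-enone.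
- The C4a stereocentre comes from a rhodium-catalysed asymmetric 1,4-addition of a (Z)-dienylzinc to cyclopentenone; the (Z)-dienyl iodide comes from propargyl alcohol.
- Ring order: five-membered ring (bought) → expanded to ring B → ring A.

Assumption: the product is isolated in the neutral form drawn (hydrogen sulfate, free carboxylic acid); locants C1–C8a of the octahydronaphthalene core are used for all intermediates.

**Step 1**
Reactants: 1 prop-2-yn-1-ol
Product: 3 (Z)-3-iodo-2-methylprop-2-en-1-ol, via alkenylmagnesium alkoxide 2 (not isolated)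
Conditions: MeMgBr (3 equiv), CuI (10 mol %), THF–Et2O, −10 → 20 °C; then I2, −10 °C
Reagents that add atoms: methylmagnesium bromide, C[Mg]Br; iodine, II
Why: Hydroxyl-directed anti carbomagnesiation (Duboudin type) puts methyl on the internal alkyne carbon and the alkoxide-chelated magnesium on the terminal one, so iodinolysis with retention gives only the Z iodide.

**Step 2**
Reactants: 3 (Z)-3-iodo-2-methylprop-2-en-1-ol
Product: 5 (2E,4Z)-5-iodo-4-methylpenta-2,4-dienal, via (Z)-3-iodo-2-methylprop-2-enal 4 (not isolated)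
Conditions: MnO2, Ph3P=CHCHO, CH2Cl2, 40 °C
Reagents that add atoms: (triphenylphosphoranylidene)acetaldehyde, O=CC=P(c1ccccc1)(c1ccccc1)c1ccccc1
Why: Tandem allylic oxidation–Wittig olefination with the stabilised ylide gives the E enal and consumes the labile Z iodo enal as it forms, so the Z iodoalkene is kept.

**Step 3**
Reactants: 5 (2E,4Z)-5-iodo-4-methylpenta-2,4-dienal
Product: 6 2-[(1E,3Z)-4-iodo-3-methylbuta-1,3-dien-1-yl]-1,3-dioxolane
Conditions: HOCH2CH2OH, pyridinium p-toluenesulfonate, benzene, reflux (Dean–Stark)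
Reagents that add atoms: ethane-1,2-diol, OCCO
Why: Acid-catalysed acetalisation masks the aldehyde for the organometallic steps without creating a stereocentre or touching either alkene geometry.

**Step 4**
Reactants: 6 2-[(1E,3Z)-4-iodo-3-methylbuta-1,3-dien-1-yl]-1,3-dioxolane; 7 cyclopent-2-en-1-one
Product: 10 trimethyl({(3R)-3-[(1Z,3E)-4-(1,3-dioxolan-2-yl)-2-methylbuta-1,3-dien-1-yl]cyclopent-1-en-1-yl}oxy)silane, via alkenyllithium 8 (not isolated), via alkenylzinc chloride 9 (not isolated)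
Conditions: t-BuLi (2 equiv), Et2O, −78 °C; ZnCl2, THF, −78 → 0 °C; then 7, [RhCl((S)-binap)]2 (3 mol % Rh), Me3SiCl, THF, 20 °C
Reagents that add atoms: chlorotrimethylsilane, C[Si](C)(C)Cl; tert-butyllithium, [Li]C(C)(C)C (lithium of 8 only); zinc dichloride, Cl[Zn]Cl (zinc and chlorine of 9 only)
Why: Iodine–lithium exchange and transmetalation retain the Z geometry, and the Hayashi-type rhodium/binap-catalysed asymmetric 1,4-addition of the organozinc with chlorosilane sets C4a by ligand control (same sense as aryl and alkenyl additions to cyclopentenone with (S)-binap) and traps the enolate regiospecifically as its silyl enol ether.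

**Step 5**
Reactants: 10 trimethyl({(3R)-3-[(1Z,3E)-4-(1,3-dioxolan-2-yl)-2-methylbuta-1,3-dien-1-yl]cyclopent-1-en-1-yl}oxy)silane
Product: 11 trimethyl({(1S,4R,5S)-4-[(1Z,3E)-4-(1,3-dioxolan-2-yl)-2-methylbuta-1,3-dien-1-yl]-6-methylbicyclo[3.1.0]hexan-1-yl}oxy)silane (cyclopropane trans to the dienyl group, both C6 epimers)
Conditions: Et2Zn, CH3CHI2, Et2O, 0 → 20 °C
Reagents that add atoms: 1,1-diiodoethane, CC(I)I
Why: Furukawa-type Simmons–Smith ethylidene transfer goes to the electron-rich silyl enol ether rather than the other alkenes and from the face opposite the dienyl group; the configuration of the methyl-bearing carbon does not matter because it becomes sp2 in step 6.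

**Step 6**
Reactants: 11 trimethyl({(1S,4R,5S)-4-[(1Z,3E)-4-(1,3-dioxolan-2-yl)-2-methylbuta-1,3-dien-1-yl]-6-methylbicyclo[3.1.0]hexan-1-yl}oxy)silane
Product: 14 (2E,4Z)-4-methyl-5-[(1R)-3-methyl-4-oxocyclohex-2-en-1-yl]penta-2,4-dienal, via chloro ketone 12 (not isolated), via enone acetal 13 (not isolated)
Conditions: FeCl3, DMF, 0 → 20 °C; NaOAc, MeOH, 60 °C; then 1 M HCl, THF, 20 °C
Reagents that add atoms: water, O (aldehyde oxygen); iron trichloride, Cl[Fe](Cl)Cl (chlorine of 12 only)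
Why: Ito–Saegusa ring expansion, in which one-electron oxidation by FeCl3 (trivalent iron) breaks the internal cyclopropane bond to give the ring-enlarged β-keto radical that takes chlorine from FeCl3, then acetate eliminates HCl to the 2-methylcyclohex-2-enone with C4a untouched, and aqueous acid unmasks the dienal.

**Step 7**
Reactants: 14 (2E,4Z)-4-methyl-5-[(1R)-3-methyl-4-oxocyclohex-2-en-1-yl]penta-2,4-dienal; 15 (Z)-but-2-en-2-ylboronic acid
Product: 17 (1S,2R,4aS,8R,8aR)-2-[(2E)-but-2-en-2-yl]-3,8-dimethyl-7-oxo-1,2,4a,5,6,7,8,8a-octahydronaphthalene-1-carbaldehyde, via trifluoroborate salt 16 (not isolated)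
Conditions: 15, KHF2, MeOH–H2O, 20 °C, evaporation; then 14, (2S,5S)-5-benzyl-2-tert-butyl-3-methylimidazolidin-4-one·CF3CO2H (20 mol %), HF (1 equiv), DME, −20 → 20 °C
Reagents that add atoms: potassium hydrogen difluoride, [K+].[F-].F (potassium and fluorine of 16 only)
Why: Proposed new method: an iminium–enamine cascade in which the imidazolidinone activates the dienal for conjugate addition of the alkenyltrifluoroborate at C2 (attack at the boron-bearing carbon on the face away from the benzyl group gives 2R, with the alkene geometry retained) and the enamine so formed closes ring A by intramolecular Michael addition of C1 to C8a on the tether face (cis fusion), while C1 and C8 settle by enolisation to the equatorial-formyl and trans-methyl arrangement; the closest known reactions are the imidazolidinone-catalysed conjugate addition of vinyl trifluoroborates to enals and the amine-catalysed reductive Michael cyclisation of enal enones, which have not been combined or applied to a 2,4-dienal.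

**Step 8**
Reactants: 17 (1S,2R,4aS,8R,8aR)-2-[(2E)-but-2-en-2-yl]-3,8-dimethyl-7-oxo-1,2,4a,5,6,7,8,8a-octahydronaphthalene-1-carbaldehyde; 18 methyl (2E)-4-bromobut-2-enoate
Product: 21 methyl (2E,4E)-5-[(1S,2R,4aS,8R,8aR)-2-[(2E)-but-2-en-2-yl]-3,8-dimethyl-7-oxo-1,2,4a,5,6,7,8,8a-octahydronaphthalen-1-yl]penta-2,4-dienoate, via phosphonium bromide 19 (not isolated), via phosphorus ylide 20 (not isolated)
Conditions: 18, PBu3, THF, 20 °C; LiN(SiMe3)2, −78 °C; then 17, −78 → 0 °C
Reagents that add atoms: tributylphosphine, CCCCP(CCCC)CCCC (phosphorus and butyl groups of 19 and 20 only)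
Why: Wittig olefination with the semi-stabilised allylic tributylphosphonium ylide reacts only at the aldehyde and forms the new double bond E, giving the (2E,4E)-dienoate with C1 already in its preferred configuration.

**Step 9**
Reactants: 21 methyl (2E,4E)-5-[(1S,2R,4aS,8R,8aR)-2-[(2E)-but-2-en-2-yl]-3,8-dimethyl-7-oxo-1,2,4a,5,6,7,8,8a-octahydronaphthalen-1-yl]penta-2,4-dienoate
Product: 22 methyl (2E,4E)-5-[(1S,2R,4aS,7S,8R,8aR)-2-[(2E)-but-2-en-2-yl]-7-hydroxy-3,8-dimethyl-1,2,4a,5,6,7,8,8a-octahydronaphthalen-1-yl]penta-2,4-dienoate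
Conditions: LiBH(s-Bu)3, THF, −78 °C; then H2O
Reagents that add atoms: none
Why: Substrate-controlled hydride reduction in which the bulky borohydride attacks the ring-B chair with equatorial C8 methyl from the equatorial direction (the 2-methylcyclohexanone pattern), giving the axial 7S alcohol cis to the methyl, while the dienoate is not reduced at −78 °C.

**Step 10**
Reactants: 22 methyl (2E,4E)-5-[(1S,2R,4aS,7S,8R,8aR)-2-[(2E)-but-2-en-2-yl]-7-hydroxy-3,8-dimethyl-1,2,4a,5,6,7,8,8a-octahydronaphthalen-1-yl]penta-2,4-dienoate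
Product: 23 methyl (2E,4E)-5-[(1S,2R,4aS,7S,8R,8aR)-2-[(2E)-but-2-en-2-yl]-3,8-dimethyl-7-(sulfooxy)-1,2,4a,5,6,7,8,8a-octahydronaphthalen-1-yl]penta-2,4-dienoate
Conditions: SO3·pyridine, pyridine, 50 °C
Reagents that add atoms: sulfur trioxide pyridine complex, O=S(=O)=O.c1ccncc1
Why: O-sulfation with the SO3–amine complex forms the S–O bond at the alcohol oxygen, so C7 keeps its configuration.

**Step 11**
Reactants: 23 methyl (2E,4E)-5-[(1S,2R,4aS,7S,8R,8aR)-2-[(2E)-but-2-en-2-yl]-3,8-dimethyl-7-(sulfooxy)-1,2,4a,5,6,7,8,8a-octahydronaphthalen-1-yl]penta-2,4-dienoate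
Product: 24 (2E,4E)-5-[(1S,2R,4aS,7S,8R,8aR)-2-[(2E)-but-2-en-2-yl]-3,8-dimethyl-7-(sulfooxy)-1,2,4a,5,6,7,8,8a-octahydronaphthalen-1-yl]penta-2,4-dienoic acid
Conditions: LiOH, THF–H2O, 0 → 20 °C; then cold 1 M HCl to pH 2
Reagents that add atoms: lithium hydroxide, [Li+].[OH-] (one oxygen of the carboxylic acid)
Why: Saponification by acyl–oxygen cleavage frees the acid while the alkyl sulfate monoester is inert to hydroxide at room temperature, and brief cold acidification gives the neutral target with every stereocentre untouched.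

**Compound list**
1 | prop-2-yn-1-ol | C#CCO | starting material
2 | bromomagnesium (Z)-3-(bromomagnesio)-2-methylprop-2-en-1-olate | Br[Mg]OC/C(C)=C\[Mg]Br | intermediate
3 | (Z)-3-iodo-2-methylprop-2-en-1-ol | OC/C(C)=C\I | intermediate
4 | (Z)-3-iodo-2-methylprop-2-enal | O=C/C(C)=C\I | intermediate
5 | (2E,4Z)-5-iodo-4-methylpenta-2,4-dienal | O=C/C=C/C(C)=C\I | intermediate
6 | 2-[(1E,3Z)-4-iodo-3-methylbuta-1,3-dien-1-yl]-1,3-dioxolane | C1COC(O1)/C=C/C(C)=C\I | intermediate
7 | cyclopent-2-en-1-one | O=C1C=CCC1 | starting material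
8 | [(1Z,3E)-4-(1,3-dioxolan-2-yl)-2-methylbuta-1,3-dien-1-yl]lithium | C1COC(O1)/C=C/C(C)=C\[Li] | intermediate
9 | chloro[(1Z,3E)-4-(1,3-dioxolan-2-yl)-2-methylbuta-1,3-dien-1-yl]zinc | C1COC(O1)/C=C/C(C)=C\[Zn]Cl | intermediate
10 | trimethyl({(3R)-3-[(1Z,3E)-4-(1,3-dioxolan-2-yl)-2-methylbuta-1,3-dien-1-yl]cyclopent-1-en-1-yl}oxy)silane | C1COC(O1)/C=C/C(C)=C\[C@@H]1C=C(O[Si](C)(C)C)CC1 | intermediate
11 | trimethyl({(1S,4R,5S)-4-[(1Z,3E)-4-(1,3-dioxolan-2-yl)-2-methylbuta-1,3-dien-1-yl]-6-methylbicyclo[3.1.0]hexan-1-yl}oxy)silane, both C6 epimers | C1COC(O1)/C=C/C(C)=C\[C@H]1CC[C@]2(O[Si](C)(C)C)C(C)[C@H]12 | intermediate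
12 | (4R)-3-chloro-4-[(1Z,3E)-4-(1,3-dioxolan-2-yl)-2-methylbuta-1,3-dien-1-yl]-2-methylcyclohexan-1-one, C2/C3 epimers | C1COC(O1)/C=C/C(C)=C\[C@H]1CCC(=O)C(C)C1Cl | intermediate
13 | (4R)-4-[(1Z,3E)-4-(1,3-dioxolan-2-yl)-2-methylbuta-1,3-dien-1-yl]-2-methylcyclohex-2-en-1-one | C1COC(O1)/C=C/C(C)=C\[C@@H]1C=C(C)C(=O)CC1 | intermediate
14 | (2E,4Z)-4-methyl-5-[(1R)-3-methyl-4-oxocyclohex-2-en-1-yl]penta-2,4-dienal | O=C/C=C/C(C)=C\[C@@H]1C=C(C)C(=O)CC1 | intermediate
15 | (Z)-but-2-en-2-ylboronic acid (methyl groups cis) | C/C=C(\C)B(O)O | starting material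
16 | potassium (Z)-but-2-en-2-yltrifluoroborate | C/C=C(\C)[B-](F)(F)F.[K+] | intermediate
17 | (1S,2R,4aS,8R,8aR)-2-[(2E)-but-2-en-2-yl]-3,8-dimethyl-7-oxo-1,2,4a,5,6,7,8,8a-octahydronaphthalene-1-carbaldehyde | C/C=C(\C)[C@@H]1C(C)=C[C@H]2CCC(=O)[C@H](C)[C@H]2[C@@H]1C=O | intermediate
18 | methyl (2E)-4-bromobut-2-enoate | COC(=O)/C=C/CBr | starting material
19 | tributyl[(2E)-4-methoxy-4-oxobut-2-en-1-yl]phosphonium bromide | COC(=O)/C=C/C[P+](CCCC)(CCCC)CCCC.[Br-] | intermediate
20 | methyl (2E)-4-(tributyl-λ5-phosphanylidene)but-2-enoate | COC(=O)/C=C/C=P(CCCC)(CCCC)CCCC | intermediate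
21 | methyl (2E,4E)-5-[(1S,2R,4aS,8R,8aR)-2-[(2E)-but-2-en-2-yl]-3,8-dimethyl-7-oxo-1,2,4a,5,6,7,8,8a-octahydronaphthalen-1-yl]penta-2,4-dienoate | C/C=C(\C)[C@@H]1C(C)=C[C@H]2CCC(=O)[C@H](C)[C@H]2[C@@H]1/C=C/C=C/C(=O)OC | intermediate
22 | methyl (2E,4E)-5-[(1S,2R,4aS,7S,8R,8aR)-2-[(2E)-but-2-en-2-yl]-7-hydroxy-3,8-dimethyl-1,2,4a,5,6,7,8,8a-octahydronaphthalen-1-yl]penta-2,4-dienoate | C/C=C(\C)[C@@H]1C(C)=C[C@H]2CC[C@H](O)[C@H](C)[C@H]2[C@@H]1/C=C/C=C/C(=O)OC | intermediate
23 | methyl (2E,4E)-5-[(1S,2R,4aS,7S,8R,8aR)-2-[(2E)-but-2-en-2-yl]-3,8-dimethyl-7-(sulfooxy)-1,2,4a,5,6,7,8,8a-octahydronaphthalen-1-yl]penta-2,4-dienoate | C/C=C(\C)[C@@H]1C(C)=C[C@H]2CC[C@H](OS(=O)(=O)O)[C@H](C)[C@H]2[C@@H]1/C=C/C=C/C(=O)OC | intermediate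
24 | (2E,4E)-5-[(1S,2R,4aS,7S,8R,8aR)-2-[(2E)-but-2-en-2-yl]-3,8-dimethyl-7-(sulfooxy)-1,2,4a,5,6,7,8,8a-octahydronaphthalen-1-yl]penta-2,4-dienoic acid | C/C=C(\C)[C@@H]1C(C)=C[C@H]2CC[C@H](OS(=O)(=O)O)[C@H](C)[C@H]2[C@@H]1/C=C/C=C/C(=O)O | target

**Step count and risks**
Total steps: 11. Longest linear sequence: 11 (1 → 24; 7, 15 and 18 are used as bought).

The three steps most likely to fail are 7, 6 and 4.

Step 7 (proposed cascade). The alkenyl addition may work but not couple with ring closure, or the Z dienal may isomerise first. The fallback sets out from 14 and 15 and returns at 17 with two known reactions. A rhodium/chiral diene-catalysed 1,4-addition of 15 to the enal of 14 ([RhCl(C2H4)2]2, a C2-symmetric bicyclo[2.2.2]octadiene ligand, KOH, dioxane–H2O; Hayashi–Miyaura type, ligand control at C2, the α-methyl enone is too hindered to react) gives (3R,4Z)-3-[(2E)-but-2-en-2-yl]-4-methyl-5-[(1R)-3-methyl-4-oxocyclohex-2-en-1-yl]pent-4-enal F1. A secondary-amine-catalysed intramolecular aldehyde–enone Michael addition (pyrrolidine/AcOH, List type) then closes ring A to 17.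

Step 6 (ring expansion with the methyl-bearing cyclopropane). The radical opening could break the external bond, since both possible radicals are secondary, and give a 2-(1-chloroethyl)cyclopentanone; the dienyl acetal is also exposed to a Lewis acid. The fallback sets out from 10 and returns at 13, which the acid of step 6 turns into 14; it keeps the same ring expansion but brings the methyl in later. Methylene transfer (Et2Zn, CH2I2) gives trimethyl({(1S,4R,5R)-4-[(1Z,3E)-4-(1,3-dioxolan-2-yl)-2-methylbuta-1,3-dien-1-yl]bicyclo[3.1.0]hexan-1-yl}oxy)silane F2. Its FeCl3 opening is the regiochemically secure parent case and gives (4R)-3-chloro-4-[(1Z,3E)-4-(1,3-dioxolan-2-yl)-2-methylbuta-1,3-dien-1-yl]cyclohexan-1-one F3, and NaOAc then gives (4S)-4-[(1Z,3E)-4-(1,3-dioxolan-2-yl)-2-methylbuta-1,3-dien-1-yl]cyclohex-2-en-1-one F4 (same spatial arrangement as 13; the descriptor changes). α-Iodination (I2, pyridine, CH2Cl2, 0 °C, dark) gives (4R)-4-[(1Z,3E)-4-(1,3-dioxolan-2-yl)-2-methylbuta-1,3-dien-1-yl]-2-iodocyclohex-2-en-1-one F5, and Suzuki methylation (MeB(OH)2, Pd(dppf)Cl2, K3PO4, dioxane–H2O) gives 13.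

Step 4 (rhodium addition of a functionalised alkenylzinc with silyl trapping). This variant is documented for arylzinc reagents; the alkenylzinc may transfer poorly or with lower selectivity. The fallback sets out from 6 (through 8) and returns at 10, replacing catalyst control by a sulfoxide auxiliary. MgBr2 converts 8 into bromo[(1Z,3E)-4-(1,3-dioxolan-2-yl)-2-methylbuta-1,3-dien-1-yl]magnesium F6. This adds to the ZnBr2-chelated Posner enone (R)-2-(4-methylbenzenesulfinyl)cyclopent-2-en-1-one F7 (known compound, from cyclopentenone and menthyl p-toluenesulfinate) on the face away from the tolyl group. The product is (3R)-3-[(1Z,3E)-4-(1,3-dioxolan-2-yl)-2-methylbuta-1,3-dien-1-yl]-2-(4-methylbenzenesulfinyl)cyclopentan-1-one F8 (sulfur as in F7, C2 epimers). Reductive desulfinylation with SmI2 (THF, −78 °C; known cleavage of α-sulfinyl ketones) gives the regiodefined samarium enolate diiodo({(3R)-3-[(1Z,3E)-4-(1,3-dioxolan-2-yl)-2-methylbuta-1,3-dien-1-yl]cyclopent-1-en-1-yl}oxy)samarium F9, and Me3SiCl returns 10.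

**Further compounds**
F1 | step 7 | (3R,4Z)-3-[(2E)-but-2-en-2-yl]-4-methyl-5-[(1R)-3-methyl-4-oxocyclohex-2-en-1-yl]pent-4-enal | C/C=C(\C)[C@@H](CC=O)/C(C)=C\[C@@H]1C=C(C)C(=O)CC1
F2 | step 6 | trimethyl({(1S,4R,5R)-4-[(1Z,3E)-4-(1,3-dioxolan-2-yl)-2-methylbuta-1,3-dien-1-yl]bicyclo[3.1.0]hexan-1-yl}oxy)silane | C1COC(O1)/C=C/C(C)=C\[C@H]1CC[C@]2(O[Si](C)(C)C)C[C@H]12
F3 | step 6 | (4R)-3-chloro-4-[(1Z,3E)-4-(1,3-dioxolan-2-yl)-2-methylbuta-1,3-dien-1-yl]cyclohexan-1-one, C3 epimers | C1COC(O1)/C=C/C(C)=C\[C@H]1CCC(=O)CC1Cl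
F4 | step 6 | (4S)-4-[(1Z,3E)-4-(1,3-dioxolan-2-yl)-2-methylbuta-1,3-dien-1-yl]cyclohex-2-en-1-one | C1COC(O1)/C=C/C(C)=C\[C@@H]1C=CC(=O)CC1
F5 | step 6 | (4R)-4-[(1Z,3E)-4-(1,3-dioxolan-2-yl)-2-methylbuta-1,3-dien-1-yl]-2-iodocyclohex-2-en-1-one | C1COC(O1)/C=C/C(C)=C\[C@@H]1C=C(I)C(=O)CC1
F6 | step 4 | bromo[(1Z,3E)-4-(1,3-dioxolan-2-yl)-2-methylbuta-1,3-dien-1-yl]magnesium | C1COC(O1)/C=C/C(C)=C\[Mg]Br
F7 | step 4 | (R)-2-(4-methylbenzenesulfinyl)cyclopent-2-en-1-one | Cc1ccc(cc1)[S@@](=O)C1=CCCC1=O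
F8 | step 4 | (3R)-3-[(1Z,3E)-4-(1,3-dioxolan-2-yl)-2-methylbuta-1,3-dien-1-yl]-2-(4-methylbenzenesulfinyl)cyclopentan-1-one, C2 epimers | C1COC(O1)/C=C/C(C)=C\[C@H]1CCC(=O)C1[S@](=O)c1ccc(C)cc1
F9 | step 4 | diiodo({(3R)-3-[(1Z,3E)-4-(1,3-dioxolan-2-yl)-2-methylbuta-1,3-dien-1-yl]cyclopent-1-en-1-yl}oxy)samarium | C1COC(O1)/C=C/C(C)=C\[C@@H]1C=C(O[Sm](I)I)CC1
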